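**Assumptions (one line each)**
- The target SMILES corresponds to (1R,5S,6R,7R)-6-(3,5-dihydroxyphenyl)-7-(4-hydroxyphenyl)-4-[(E)-2-(4-hydroxyphenyl)ethenyl]bicyclo[3.2.1]oct-3-ene-2,8-dione, with the 6-aryl endo (syn to the enone bridge), the 7-aryl exo (syn to the C8 carbonyl) and the two aryls trans.
- trans-Resveratrol is treated as a bulk commercial starting material; reagents and catalysts are named in the conditions and not numbered.

**Retrosynthetic overview**
1. Disconnect the styryl C=C last: target ⇒ 4-methyl bicyclic enedione 3 + 4-hydroxybenzaldehyde (vinylogous aldol condensation at the only enolisable carbon).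
2. Disconnect C5–C6 and C1–C7 of 3: oxidative, dearomative (3+2) annulation of orcinol (C4 and C2 as the C,C-bis-nucleophile) with the 2e-oxidised stilbene unit of resveratrol.
3. Ring order: the six-membered ring is the orcinol ring itself; the cyclopentanone ring is closed on it in one operation (C5–C6 first, then C1–C7), which breaks both the aromaticity and the C2v symmetry of orcinol and sets all four stereocentres.
4. Oxygen mapping: orcinol C3–OH becomes the bridging C8 ketone, C1–OH becomes the C2 ketone, and C5(CH3)=C6 becomes the C4=C3 enone.

**Route**

Step 1
Reactants: 1, orcinol (5-methylbenzene-1,3-diol), 5 equiv; 2, trans-resveratrol (limiting).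
Product: 3, (1R,5S,6R,7R)-6-(3,5-dihydroxyphenyl)-7-(4-hydroxyphenyl)-4-methylbicyclo[3.2.1]oct-3-ene-2,8-dione.
Conditions: DDQ (0.95 equiv, slow addition), 3,3′-bis(2,4,6-triisopropylphenyl)-BINOL N-triflylphosphoramide (10 mol %, used as whichever enantiomer delivers 3), 4 Å MS, EtOAc/CH2Cl2 1:2, −60 °C; cold filtration through silica and chromatography without base. The sense of induction cannot be predicted; assign it on 3 by X-ray or ECD.
Reagents that add atoms: none (DDQ only removes two H; both carbon partners are the listed reactants).
Why: Proposed new method: DDQ takes hydride (2e⁻/H⁺) from the 4-hydroxystilbene to give the quinone-methide carbenium ion, held as an ion pair with the chiral, very weakly basic phosphoramidate; orcinol attacks its Cβ (the carbon bearing the 3,5-dihydroxyphenyl ring) through C4 (para to one OH, ortho to the other, the kinetic site) on the enantiotopic face selected by the anion hydrogen-bonded to the ortho OH, with the aryl turned away from that anion (endo), which sets C5 and C6; loss of the O–H proton gives a neutral cyclohexadienone that still carries a p-quinone methide, and 5-exo Michael closure from the carbon between the two oxygens should outrun enolisation (which needs a base the medium lacks), fixing C1 by the bridge and C7 trans to the C6 aryl; closest known reactions are the cationic quinone–styrene [5+2] cycloaddition to bicyclo[3.2.1]oct-3-ene-2,8-diones (Büchi/Engler type), chiral-acid-catalysed formal [3+2] annulations of quinone derivatives with styrenes, and 2e-oxidative 8–10′ coupling of resveratrol.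

Step 2
Reactants: 3; 4, 4-hydroxybenzaldehyde (1.3 equiv).
Product: 5, (1R,5S,6R,7R)-6-(3,5-dihydroxyphenyl)-7-(4-hydroxyphenyl)-4-[(E)-2-(4-hydroxyphenyl)ethenyl]bicyclo[3.2.1]oct-3-ene-2,8-dione.
Conditions: Et3N (6 equiv), TMSOTf (5.5 equiv), CH2Cl2, −78 → 0 °C; then TMSOTf (1.0 equiv), −78 → −20 °C; MeOH, aq. citric acid, rt.
Reagents that add atoms: none (the new CH=CH–aryl atoms come from reactant 4; the TMS groups are removed on work-up and the aldehyde oxygen leaves as water).
Why: One-pot soft enolisation / vinylogous Mukaiyama aldol condensation: all phenols are silylated in situ (no phenoxide, so no quinone-methide retro-Michael), the 4-methyl group is the only enolisable position (C1 and C5 are bridgeheads, C8 has no enolisable α-carbon) and gives the exocyclic silyl dienol ether, which adds through its terminal CH2 to the TMSOTf-activated aldehyde, and E1 loss of TMSOH through the p-siloxybenzyl cation gives the conjugated (E)-styryl dienone; no stereocentre is touched and acidic methanol cleaves the aryl TMS ethers.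

**Compound list**

1 | orcinol (5-methylbenzene-1,3-diol) | Cc1cc(O)cc(O)c1 | starting material
2 | trans-resveratrol | Oc1ccc(/C=C/c2cc(O)cc(O)c2)cc1 | starting material
3 | (1R,5S,6R,7R)-6-(3,5-dihydroxyphenyl)-7-(4-hydroxyphenyl)-4-methylbicyclo[3.2.1]oct-3-ene-2,8-dione | O=C1C=C(C)[C@H]2C(=O)[C@@H]1[C@H](c1ccc(O)cc1)[C@H]2c1cc(O)cc(O)c1 | intermediate
4 | 4-hydroxybenzaldehyde | O=Cc1ccc(O)cc1 | starting material
5 | (1R,5S,6R,7R)-6-(3,5-dihydroxyphenyl)-7-(4-hydroxyphenyl)-4-[(E)-2-(4-hydroxyphenyl)ethenyl]bicyclo[3.2.1]oct-3-ene-2,8-dione | O=C1C=C(/C=C/c2ccc(O)cc2)[C@H]2C(=O)[C@@H]1[C@H](c1ccc(O)cc1)[C@H]2c1cc(O)cc(O)c1 | target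

**Totals**
Total step count: 2. Longest linear sequence: 2.

**Most likely failure points and fallbacks** (the route has only two steps, so two of the three points lie within step 1)

1. Step 1, mode of ring closure. The dienone may enolise before C-closure, giving the aromatic trans-2,3-diaryl-dihydrobenzofuran by O-closure, or orcinol may attack first through C2 and give the aryl-swapped regioisomer. Fallback: use phloroglucinol as the arene, whose keto tautomer is far more accessible so C,C-annulation is intrinsically favoured; this gives the bicyclo[3.2.1]octane-2,4,8-trione, and the styryl arm is then installed by enol triflation and Suzuki coupling with an (E)-4-hydroxystyrylboronate, accepting a C2/C4 regioisomer separation.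

2. Step 1, stereocontrol. Ion-pair control by the chiral anion may be weak against the racemic background reaction of the DDQH⁻ ion pair, and the endo/exo preference at C6 is predicted, not established. Fallback: run the annulation without chiral control (diphenyl phosphate, or neutral radical–radical cross-coupling with Ag2O) and resolve rac-3 by preparative chiral SFC, removing the 6,7-bis-epimer by ordinary chromatography.

3. Step 2, stability of the core. Free TMSOTf could ionise the C1–C7 bond (retro-Mukaiyama–Michael through the p-siloxybenzyl cation) and funnel the core to the aromatic dihydrobenzofuran. Fallback: carry the styryl arm through the key step by replacing orcinol with 4′-O-acetylresveratrol (lipase CAL-B, vinyl acetate), so that the endgame is only a neutral lipase-mediated deacetylation with no C–C bond formation on the bicyclic core.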